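The runs are calculated for an exercise; noise was put on by code.

Add up what partner is owed before reckoning any rate. These are the flasks, the runs and the questions.

| setting | zeta | delta | epsilon | east | south-west |
|---|---|---|---|---|---|
| starting material | 0.16 M | 0.16 M | 0.16 M | 0.16 M | 0.16 M |
| partner | 0.27 M | 0.31 M | 0.208 M | 0.400 M | 0.208 M |
| second substrate | 0.080 M | 0.080 M | 0.080 M | 0.0800 M | 0.0800 M |
| precatalyst | 0.80 mM | 0.80 mM | 1.5 mM | 2.5 mM | 0.80 mM |
| temperature | 65 °C | 80 °C | 65 °C |  |  |
| remark | run made earlier | run made earlier | run made earlier | at 90 °C throughout | at 70 °C until 12 h, from then on at 90 °C |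
| time |  |  |  | 2.5 d | 2.5 d |

zeta run (percent of the starting material charged)

| time / d | target / % | starting material / % |
|---|---|---|
| 0.208 | 5.0 | 96.6 |
| 0.500 | 17.8 | 80.8 |
| 1.04 | 46.1 | 54.1 |
| 2.50 | 76.0 | 24.2 |

delta run (percent of the starting material charged)

| time / h | target / % | starting material / % |
|---|---|---|
| 10.0 | 49.9 | 49.1 |
| 20.0 | 75.7 | 25.8 |
| 30.0 | 86.3 | 13.2 |
| 40.0 | 93.4 | 10.9 |

epsilon run (percent of the starting material charged)

| time / d | target / % | starting material / % |
|---|---|---|
| 0.625 | 28.3 | 72.0 |
| 1.25 | 52.4 | 47.1 |
| 2.08 | 67.3 | 32.8 |
| 2.50 | 70.8 | 28.3 |

(standard deviation of a reading: 1 percentage point)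

- the winner by amount of target, in percent of the starting material charged; "neither" if no more than 2 percentage points parts them (east / south-west / neither)
- how much target is there at the end, in percent of the starting material charged: east
- how much target is there at the end, in percent of the starting material charged: south-west

In east and south-west, starting material and second substrate together claim 0.240 M of partner if each takes it one to one. That is our assumption, for no run reads partner or second substrate. South-west holds 0.208 M, less than the claim, so there partner is the limiting reagent. We call the partner share the charged partner minus the charged second substrate, over the charged starting material: 80.0% in south-west. East holds 0.400 M, more than the claim, so its target can reach the whole charge.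

Delta has south-west's precatalyst charge, so we replace its curve by one mean rate of closing the distance to the whole charge: 1.62 d⁻¹ at 80 °C. Zeta needs 1.04 d for about what delta makes in 10.0 h, a factor of 2.50 that we read as temperature, setting aside their different partner charges. Stretched over the step from 80 °C to 90 °C it becomes 1.84, which gives 2.98 d⁻¹, and we assume that south-west closes on its share at this rate. From zeta's 17.8% at 12 h, with 2.00 d at that rate, we commit to 79.8% in south-west. East, closing on the whole charge at that same rate, with no credit for holding more partner and precatalyst than delta, comes to 99.9%.

The weak link is that mean, and the aim it closes on. Epsilon has south-west's partner charge, hence the same share. Towards the share, epsilon's rate runs 1.00 d⁻¹ early and 0.768 d⁻¹ late. Towards the whole charge it runs 0.655 d⁻¹ and 0.270 d⁻¹. So we keep the share, and the rate of delta's middle interval, 1.38 d⁻¹, moves our south-west number by just 0.23 percentage points.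

The forecast names east as winner, with 98% in east and 90% in south-west, holding that “Second substrate cannot be limiting”. Our south-west number is lower.

The flasks give 100% in east and 78.0% in south-west, so east wins.

    partner + precatalyst → catalyst + spent reagent (k = 0.289 L mol⁻¹ h⁻¹, Ea = 87.0 kJ mol⁻¹)
    starting material + partner + catalyst → catalyst + target (k = 463 L² mol⁻² h⁻¹, Ea = 38.0 kJ mol⁻¹)
    second substrate + partner + catalyst → catalyst + second product (k = 559 L² mol⁻² h⁻¹, Ea = 53.0 kJ mol⁻¹)
    (constants at 70 °C)

In east at 0.0895 d, partner's half-life by the target step is 0.22 d against 23 d by the passing of precatalyst into catalyst, and the target step uses partner at 1.9 times the rate of the second-substrate step. South-west's 78.0% stands 2 points under its partner share of 80.0%, with 4.8% of its partner and 9.5% of its second substrate left, and after 25.0 d it holds 82.7%, above that share, with 6.44% of its second substrate unused. The flask like east but with 0.40 M of starting material has a partner share of 80.0% and holds 80.9% at 2.50 d, with partner at 0%.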